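Rings A and C each carry two ortho oxygens that must end up different: O2'/O2'' sulfated, O6'/O6'' free. Both rings are therefore cut at C2'–C3' (C2''–C3'') back to 3-aryl-4-benzyloxy-6-methyl-2-pyranones mounted on C1 and C3 of a tris(benzyloxy) ring B. In such a pyranone the two atoms flanking the aryl-bearing carbon are already unlike: a lactone carbonyl and an enol ether carbon. One treatment with sodium benzyloxide opens both lactones and recloses them through carbon. This turns two heterocycles into two benzene rings whose O2' and O4' emerge as free phenols while O6' stays benzylated. Bulky silylation of O4', sulfation of O2' and deprotection complete the route.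

Key step: step 5

Assumption: the target is drawn without axial descriptors, so the syn/anti mixture about the two tetra-ortho-oxygenated biaryl axes is accepted, and the sulfate esters are carried as sodium salts and protonated only at the very end, because the target is drawn as the bis(hydrogen sulfate).

Locants: ring B is C1–C6 with rings A and C on C1 and C3. Ring A is primed and ring C double-primed, each counted from its biaryl carbon so that the sulfated oxygen is O2' (O2'').

Step 1
Reactants: 1 2,4-diacetylphloroglucinol; 2 benzyl bromide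
Product: 3 1,1'-[2,4,6-tris(benzyloxy)benzene-1,3-diyl]diethanone
Conditions: BnBr (4 equiv), K2CO3 (5 equiv), DMF, 70 °C
Reagents that add atoms: benzyl bromide, BrCc1ccccc1
Why: Williamson ether synthesis, in which the three phenols are acidified by the flanking acetyl groups and their phenoxides should alkylate on oxygen in a dipolar aprotic medium, heat and excess halide serving only to break the chelates to the carbonyl groups.

Step 2
Reactants: 3 1,1'-[2,4,6-tris(benzyloxy)benzene-1,3-diyl]diethanone
Product: 4 dimethyl 2,2'-[2,4,6-tris(benzyloxy)benzene-1,3-diyl]diacetate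
Conditions: Tl(NO3)3·3H2O (2.2 equiv), MeOH–HC(OMe)3 (1:1), 0 °C to rt
Reagents that add atoms: methanol, CO
Why: Oxidative 1,2-aryl shift of an aryl methyl ketone with trivalent thallium (McKillop–Taylor reaction), in which the enol ether is oxythallated at its terminal carbon and the electron-rich ring B, twisted out of the carbonyl plane and so aligned for migration, shifts as monovalent thallium departs, turning each acetyl group into CH2CO2Me under conditions that aryl benzyl ethers tolerate in isoflavone-type rearrangements.

Step 3
Reactants: 4 dimethyl 2,2'-[2,4,6-tris(benzyloxy)benzene-1,3-diyl]diacetate; 5 diketene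
Product: 7 3,3'-[2,4,6-tris(benzyloxy)benzene-1,3-diyl]bis(4-hydroxy-6-methyl-2H-pyran-2-one), via bis(3,5-dioxohexanoate) diester 6 (not isolated)
Conditions: LiN(SiMe3)2 (4.4 equiv), THF, −78 °C; diketene (2.6 equiv), −78 to 0 °C; AcOH; solvent change to PhMe, DBU (3 equiv), 80 °C; aq. HCl work-up
Reagents that add atoms: diketene, C=C1CC(=O)O1
Why: C-Acetoacetylation of an ester enolate (crossed Claisen-type acylation), in which each arylacetate enolate opens diketene at its acyl carbon, the surplus amide base absorbs the acidic proton of the adduct, and after neutralisation DBU lets the C5 enol oxygen displace methoxide in a 6-exo-trig lactonisation, the usual fate of 3,5-dioxo esters under mild base.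

Step 4
Reactants: 7 3,3'-[2,4,6-tris(benzyloxy)benzene-1,3-diyl]bis(4-hydroxy-6-methyl-2H-pyran-2-one); 2 benzyl bromide
Product: 8 3,3'-[2,4,6-tris(benzyloxy)benzene-1,3-diyl]bis[4-(benzyloxy)-6-methyl-2H-pyran-2-one]
Conditions: BnBr (2.5 equiv), K2CO3 (3 equiv), DMF, 40 °C
Reagents that add atoms: benzyl bromide, BrCc1ccccc1
Why: O-Alkylation of a vinylogous acid (Williamson type), in which the pyranon-4-olate should take up the benzylic halide mainly at O4 as triacetic acid lactone does, carbon alkylation being shut off because C3 already carries the bulky ring B.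

Step 5
Reactants: 8 3,3'-[2,4,6-tris(benzyloxy)benzene-1,3-diyl]bis[4-(benzyloxy)-6-methyl-2H-pyran-2-one]
Product: 10 terphenyl tetraol (ring B: 2,4,6-tris(benzyloxy); rings A and C: 2,4-dihydroxy-6-benzyloxy), via ring-opened bis(benzyl ester) 9 (not isolated)
Conditions: NaOCH2Ph (1.0 M in PhCH2OH, 8 equiv), Ar, strictly dry, 150–160 °C; cold 1 M HCl
Reagents that add atoms: none
Why: Benzyloxide adds to each lactone carbonyl (pyranone C2) and expels the C6 enolate oxygen, giving the arm of 9 in which the benzyl ester carbon and the acetonyl chain stand cis on the former C3=C4 bond (the vinylogous enolate can restore this geometry should it be lost). Reversible deprotonation of the terminal methyl group then lets that carbon (future C3') attack the ester carbon (future C2'), benzyloxide leaves, and the cyclohexadienone tautomerises to a resorcinol that is drained from all equilibria as its bis(phenoxide), which is why more than four equivalents of base are charged. The closest known reaction type is the alkoxide-induced recyclisation of 4-methoxy-6-methyl-2-pyranone to phloroglucinol monomethyl ether, an intramolecular Claisen (Dieckmann-like) condensation. Ring A and ring C each close in the 6-(enolendo)-exo-trig mode, because the enolate C=C (C3'=C4') ends up inside the new ring while the ester C=O is exocyclic to it. No stereocentre is formed and the two biaryl axes are left uncontrolled. The step needs carbon rather than oxygen closure and an untouched C4 ether: relactonisation is reversible whereas aromatisation is not, no other carbon closure is open because pyranone C3 carries no hydrogen, and the matched alkoxide makes ester exchange and addition–elimination at C4 degenerate, so the lactone carbonyl oxygen ends as O2'–H, the ring oxygen as O4'–H and the benzyl ether as O6'.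

Step 6
Reactants: 10 terphenyl tetraol; 11 tert-butyl(chloro)diphenylsilane
Product: 12 bis(O4-silyl) terphenyl diol (as 10 but O4' and O4'' carry t-BuPh2Si; O2'–H and O2''–H free)
Conditions: t-BuPh2SiCl (2.1 equiv), imidazole (5 equiv), DMF, 0 °C to rt
Reagents that add atoms: tert-butyl(chloro)diphenylsilane, CC(C)(C)[Si](Cl)(c1ccccc1)c1ccccc1
Why: Sterically controlled phenol silylation, in which the bulky chlorosilane should react only at O4' and O4'', each flanked by two ring hydrogens, whereas O2' and O2'' lie beside the perpendicular tris(benzyloxy) ring B and can hydrogen-bond to its ether oxygens.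

Step 7
Reactants: 12 bis(O4-silyl) terphenyl diol; 13 sulfur trioxide–pyridine complex
Product: 15 disodium terphenyl O2',O2''-bis(sulfate) (ring B: 2,4,6-tris(benzyloxy); rings A and C: 2-sulfonatooxy-4-hydroxy-6-benzyloxy), via silylated bis(pyridinium sulfate) 14 (not isolated)
Conditions: SO3·pyridine (8 equiv), pyridine, 50 °C; then 1 M NaOH, THF–MeOH, 40 °C, Ar; AcOH to pH 8
Reagents that add atoms: sulfur trioxide–pyridine complex, O=S(=O)([O-])[n+]1ccccc1; sodium hydroxide, [Na+].[OH-]
Why: O-Sulfation of a phenol with an amine–SO3 complex, in which the small electrophile reaches the hindered ortho phenols that the silane could not, and the basic work-up, to which aryl sulfate monoester anions are inert, exchanges pyridinium for sodium and cleaves the base-labile aryl silyl ethers by attack of hydroxide at silicon.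

Step 8
Reactants: 15 disodium terphenyl O2',O2''-bis(sulfate)
Product: 17 target CNP0320583.0 ([1,1':3',1''-terphenyl]-2,2',2'',4,4',4'',6,6',6''-nonol 2,2''-bis(hydrogen sulfate)), via target disodium salt 16 (not isolated)
Conditions: H2 (1 atm), Pd/C (10 wt %), MeOH–H2O, rt; filter under Ar; 0.1 M HCl (2.0 equiv), 0 °C; C18 desalting, freeze-drying
Reagents that add atoms: none
Why: Catalytic hydrogenolysis of aryl benzyl ethers, whose neutral conditions should cleave all five benzylic C–O bonds without touching the S–O or aryl C–O bonds of the sulfate salts, followed by brief cold protonation with exactly two equivalents of acid to give the hydrogen sulfate form drawn for the target.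

Compound list
1 | 2,4-diacetylphloroglucinol | CC(=O)c1c(O)cc(O)c(C(C)=O)c1O | starting material
2 | benzyl bromide | BrCc1ccccc1 | starting material
3 | 1,1'-[2,4,6-tris(benzyloxy)benzene-1,3-diyl]diethanone | CC(=O)c1c(OCc2ccccc2)cc(OCc2ccccc2)c(C(C)=O)c1OCc1ccccc1 | intermediate
4 | dimethyl 2,2'-[2,4,6-tris(benzyloxy)benzene-1,3-diyl]diacetate | COC(=O)Cc1c(OCc2ccccc2)cc(OCc2ccccc2)c(CC(=O)OC)c1OCc1ccccc1 | intermediate
5 | diketene (4-methylideneoxetan-2-one) | C=C1CC(=O)O1 | starting material
6 | dimethyl 2,2'-[2,4,6-tris(benzyloxy)benzene-1,3-diyl]bis(3,5-dioxohexanoate), tautomer and epimer mixture at the labile C2 centres | COC(=O)C(C(=O)CC(C)=O)c1c(OCc2ccccc2)cc(OCc2ccccc2)c(C(C(=O)OC)C(=O)CC(C)=O)c1OCc1ccccc1 | intermediate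
7 | 3,3'-[2,4,6-tris(benzyloxy)benzene-1,3-diyl]bis(4-hydroxy-6-methyl-2H-pyran-2-one) | Cc1cc(O)c(-c2c(OCc3ccccc3)cc(OCc3ccccc3)c(-c3c(O)cc(C)oc3=O)c2OCc2ccccc2)c(=O)o1 | intermediate
8 | 3,3'-[2,4,6-tris(benzyloxy)benzene-1,3-diyl]bis[4-(benzyloxy)-6-methyl-2H-pyran-2-one] | Cc1cc(OCc2ccccc2)c(-c2c(OCc3ccccc3)cc(OCc3ccccc3)c(-c3c(OCc4ccccc4)cc(C)oc3=O)c2OCc2ccccc2)c(=O)o1 | intermediate
9 | dibenzyl (2E,2'E)-2,2'-[2,4,6-tris(benzyloxy)benzene-1,3-diyl]bis[3-(benzyloxy)-5-oxohex-2-enoate] | CC(=O)C/C(OCc1ccccc1)=C(\C(=O)OCc1ccccc1)c1c(OCc2ccccc2)cc(OCc2ccccc2)c(/C(C(=O)OCc2ccccc2)=C(\OCc2ccccc2)CC(C)=O)c1OCc1ccccc1 | intermediate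
10 | terphenyl tetraol: ring B 2,4,6-tris(benzyloxy); rings A and C each 2-hydroxy, 4-hydroxy, 6-benzyloxy | Oc1cc(O)c(-c2c(OCc3ccccc3)cc(OCc3ccccc3)c(-c3c(O)cc(O)cc3OCc3ccccc3)c2OCc2ccccc2)c(OCc2ccccc2)c1 | intermediate
11 | tert-butyl(chloro)diphenylsilane | CC(C)(C)[Si](Cl)(c1ccccc1)c1ccccc1 | starting material
12 | terphenyl diol: as 10 with O4' and O4'' as tert-butyldiphenylsilyl ethers, O2'–H and O2''–H free | Oc1cc(O[Si](c2ccccc2)(c2ccccc2)C(C)(C)C)cc(OCc2ccccc2)c1-c1c(OCc2ccccc2)cc(OCc2ccccc2)c(-c2c(O)cc(O[Si](c3ccccc3)(c3ccccc3)C(C)(C)C)cc2OCc2ccccc2)c1OCc1ccccc1 | intermediate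
13 | sulfur trioxide–pyridine complex | O=S(=O)([O-])[n+]1ccccc1 | starting material
14 | bis(pyridinium) salt of the O2',O2''-bis(sulfate) of 12 | [O-]S(=O)(=O)Oc1cc(O[Si](c2ccccc2)(c2ccccc2)C(C)(C)C)cc(OCc2ccccc2)c1-c1c(OCc2ccccc2)cc(OCc2ccccc2)c(-c2c(OS(=O)(=O)[O-])cc(O[Si](c3ccccc3)(c3ccccc3)C(C)(C)C)cc2OCc2ccccc2)c1OCc1ccccc1.c1cc[nH+]cc1.c1cc[nH+]cc1 | intermediate
15 | disodium O2',O2''-bis(sulfate): ring B 2,4,6-tris(benzyloxy); rings A and C each 2-sulfonatooxy, 4-hydroxy, 6-benzyloxy | [Na+].[Na+].[O-]S(=O)(=O)Oc1cc(O)cc(OCc2ccccc2)c1-c1c(OCc2ccccc2)cc(OCc2ccccc2)c(-c2c(OS(=O)(=O)[O-])cc(O)cc2OCc2ccccc2)c1OCc1ccccc1 | intermediate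
16 | disodium salt of the target | [Na+].[Na+].[O-]S(=O)(=O)Oc1cc(O)cc(O)c1-c1c(O)cc(O)c(-c2c(O)cc(O)cc2OS(=O)(=O)[O-])c1O | intermediate
17 | CNP0320583.0, [1,1':3',1''-terphenyl]-2,2',2'',4,4',4'',6,6',6''-nonol 2,2''-bis(hydrogen sulfate) | O=S(=O)(O)Oc1cc(O)cc(O)c1-c1c(O)cc(O)c(-c2c(O)cc(O)cc2OS(=O)(=O)O)c1O | target

Total step count: 8. Longest linear sequence: 8 steps (1 to 17).

Steps most likely to fail

1. Step 5.
What may go wrong:
- The shielded lactones may open sluggishly, because the base may merely deprotonate the C6 methyl groups.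
- The acetyl end may be lost by retro-Claisen cleavage.
- Hydride transfer from the alkoxide or ether cleavage may occur at the temperature required.
- Only one of the two arms may close.

Fallback, setting out from 8 and returning at 10: opening and closure are uncoupled instead of being run under one thermodynamic regime. Mg(OCH2Ph)2 (from Bu2Mg and PhCH2OH) in THF–PhCH2OH at about 60 °C should open both lactones by chelation-assisted transesterification. The bis(keto ester) 9 is then isolated after a buffered quench. LiN(i-Pr)2 (about 5 equiv) in THF at −78 to 0 °C converts each arm into its dianion. The terminal carbanion of that dianion is far more nucleophilic than the equilibrium enolate and should close onto the ester below room temperature, as in the polyanion Claisen cyclisations used for poly-β-carbonyl chains. This fallback makes no compound that the list lacks.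

2. Step 2.
What may go wrong:
- Enol ether formation may be slow at ketones flanked by two ortho ethers.
- The oxidant may attack the nucleophilic C5–H position of ring B.
- The reaction may stall after one of the two migrations.

Fallback, setting out from 3 and returning at 4: the carbonyl function is moved to the chain end by sulfur chemistry rather than by an aryl shift. A Willgerodt–Kindler reaction (S8, morpholine, 130 °C) should give the bis(thiomorpholide) F1. KOH in aqueous ethanol at reflux hydrolyses it to the benzene-1,3-diyldiacetic acid F2. MeI with K2CO3 in DMF then gives 4.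

3. Step 3.
What may go wrong:
- The acidic adduct may transfer a proton to unreacted enolate.
- The base may oligomerise diketene.
- The second arm may react incompletely.

Fallback, setting out from 4 and returning at 6: each chain is built from two C2 units instead of one C4 unit. LiN(SiMe3)2 followed by 1-acetylimidazole in THF at −78 °C should give the bis(α-aryl acetoacetate) F3. LiN(i-Pr)2 (2.2 equiv per arm) then generates the α,γ-dianions. These are acylated at the γ-carbon by N-methoxy-N-methylacetamide (γ-acylation of β-keto ester dianions) to give 6, which enters the DBU stage of step 3.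

Further compounds
F0 | step 5 | none | none
F1 | step 2 | 2,2'-[2,4,6-tris(benzyloxy)benzene-1,3-diyl]bis[1-(morpholin-4-yl)ethanethione] | S=C(Cc1c(OCc2ccccc2)cc(OCc2ccccc2)c(CC(=S)N2CCOCC2)c1OCc1ccccc1)N1CCOCC1
F2 | step 2 | 2,2'-[2,4,6-tris(benzyloxy)benzene-1,3-diyl]diacetic acid | OC(=O)Cc1c(OCc2ccccc2)cc(OCc2ccccc2)c(CC(=O)O)c1OCc1ccccc1
F3 | step 3 | dimethyl 2,2'-[2,4,6-tris(benzyloxy)benzene-1,3-diyl]bis(3-oxobutanoate) | COC(=O)C(C(C)=O)c1c(OCc2ccccc2)cc(OCc2ccccc2)c(C(C(C)=O)C(=O)OC)c1OCc1ccccc1
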